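## The problem

Compound 33 is an eremophilane: a trans-fused decalin (ring A = C1–C5 with C10, ring B = C5–C10) with seven ring stereocentres, esterified at O3 with a diester chain that holds two (Z)-enoates and one (S)-carbinol carbon. The ring work has to create the quaternary C5 with its methyl group (C14) next to a cis methyl group on C4 (C15), place H10 trans to C14, and put the C7 isopropenyl group and the cis-8,9-diol on the face opposite to C14. The centres form a chain of command: C8 and C9 can be bought as a sugar diol, C7 can be set from C8 by 1,2-induction, these three can decide the face on which C5–C10 forms, C4 can follow from an alkene geometry, and C3, whose oxygen is equatorial and trans to C15, is the thermodynamic epimer and can be set last. This matters because a hydride reagent must approach a C3 ketone along the equatorial path to avoid the syn-axial C14 and is expected to give the axial alcohol; an equilibrating electron-transfer reduction is expected to give the equatorial one. The fragile parts are the (Z)-enoates (isomerised by nucleophilic acylation catalysts, and closing to a butenolide once the γ-oxygen is free), the isopropenyl group (acid, unselective hydrogenation) and the diol, which must stay masked until O3 is acylated. The structure opens up because C1–C10–C9–C8–C7 is an unbranched five-carbon chain carrying, at C9/C8, the erythro diol of C3/C4 of 2-deoxy-D-ribose (1), and because ring A is the formal Diels–Alder adduct of a C10=C1–C2=C3 diene and a C4=C5 dienophile joined through C6–C7–C8–C9, with the C3 oxygen and the C15 carbon placed where a donor on the diene and an acceptor on the dienophile are wanted.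

## Retrosynthesis

**33 ⇒ 32.** The two (Z)-alkenes of the side chain are traced back to two alkynes, so the last step is a double syn-semihydrogenation. A (Z)-enoic acid risks isomerisation when its carboxyl group is activated, and a (Z)-γ-hydroxy enoate lactonises; ynoates can do neither. The forward step must reduce two conjugated alkynes and leave the 1,1-disubstituted isopropenyl alkene alone.

**32 ⇒ 31 ⇒ 22 + 30.** The diol is re-masked as the acetonide it has carried since the first step, and the C3–O acyl bond is cut. Attaching the chain in two halves would cost two more operations on the precious core; one esterification with the complete acid 30 is shorter in the linear sequence. The core alcohol 22 has no carbonyl and only one free hydroxyl. The forward step is acylation of an equatorial secondary alcohol flanked by the C4 methyl group, then mild aqueous acid.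

**30 ⇒ 29 ⇒ 27 + 28, and 27 ⇒ 26 ⇒ 24 ⇒ 23.** The inner ester C–O bond and the bond between the carboxyl carbon and the alkyne are cut. The tert-butyl ester is chosen because it can be removed without base or nucleophile (the inner propargylic ester is labile) and without zerovalent palladium (which would ionise that ester). The stereocentre is bought with alcohol 23; acid 28 is commercial.

**22 ⇒ 20 (through 21) ⇒ 19 ⇒ 18.** The C3 configuration and the saturation of C1–C2 are both traced to the ring A enone 20. The cycloaddition below necessarily places the C3 oxygen on the β face (axial), so C3 must be corrected. Substitution with inversion at this hindered axial position invites elimination and would still leave the C1=C2 alkene, which cannot be hydrogenated beside the isopropenyl group. Oxidation followed by dissolving-metal reduction removes the alkene as part of an enone and sets the equatorial alcohol in one operation.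

**18 ⇒ 17 ⇒ 16 ⇒ 15.** The C15 methyl group is traced to the ester through the primary alcohol and its sulfonate. This is done while O3 still carries its silyl group, so that no free hydroxyl sits 1,3 to the sulfonate and neither oxetane formation nor fragmentation can compete with hydride displacement.

**15 ⇒ 14 (key disconnection).** The C3–C4 and C5–C10 bonds are cut, which opens both rings at once. An intermolecular Diels–Alder reaction would offer no control of regiochemistry or face at a trisubstituted dienophile, and an annulation building ring A onto a cyclohexanone would bring none of the ring B oxygens. The precursor 14 is acyclic with three stereocentres in place of seven. The forward reaction must choose one diene face and the ester-endo mode.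

**14 ⇒ 13 ⇒ 12.** No carbon–carbon bond is cut: the silyloxydiene is the γ-enolised form of enal 13, and the enal is the reduced form of a Weinreb amide. The amide is chosen as the aldehyde precursor because it survives oxidation, olefination, cuprate addition and phosphonate olefination, and can then be reduced ahead of the enoate.

**12 ⇒ 10 + 11.** The C4=C5 bond is cut by phosphonate olefination of the methyl ketone 10; the ester carbon of 11 becomes C15. The forward step must give the (E)-enoate, since its geometry becomes the cis relation of C14 and C15.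

**10 ⇒ 7 + 8.** The C7–C11 bond is cut: conjugate addition of an isopropenyl copper reagent to the γ-alkoxy enone 7, with C8 directing. Setting C7 here, before ring formation, lets it help choose the diene face later.

**7 ⇒ 4 + 5 (through 6), 4 ⇒ 2 + 3, 2 ⇒ 1.** The C6=C7 and C1=C2 alkenes are cut by two stabilised-ylide olefinations. The first opens the lactol 2 and frees the C7 hydroxyl in the same step, so the two ends of 1 are differentiated without protecting-group steps.

## Roads not taken

**Alternative 1:** The cut is the C5–C14 bond: the angular methyl group is seen as one carbon of a cyclopropane across C5–C10, and the bicycle as the reduced form of the aromatic ketone A1. Birch reduction and ketalisation would lead to the allylic alcohol A2, whose C9 hydroxyl binds a zinc carbenoid and delivers CH2 to the tetrasubstituted C5=C10 alkene on its own face to give A3 (Simmons–Smith type). Oxidation at C9 and reductive opening of the cyclopropyl ketone would then reveal C14 and H10. Its merits are a cheap aromatic start, robust reactions, and a quaternary centre set by one of the most dependable directed reactions, with no endo/exo question. For this target the weak points are three. The material is racemic unless C9 is set by resolution or asymmetric reduction. C4 is fixed in a protonation that takes no notice of C9. Ring B arrives with oxygen only at C9, so the C8 hydroxyl and C7 isopropenyl group must be added afterwards by enolate chemistry, each with its own stereochemical question. C3 would still need the same equilibrating reduction as in the chosen plan. In reliability of the quaternary centre this road is better; the chosen plan answers with C7, C8 and C9 in place before any ring is formed, in one enantiomer, and a much shorter path from ring closure to the core.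

**Alternative 2:** The cut is the C8–C9 bond: ring B would close by reductive coupling of the dialdehyde A4 with a divalent samarium reagent, whose bridged diketyl gives the cis-diol A5. The cis relation of the diol is a direct consequence of the mechanism, and the C3 oxygen is carried from the start in its final configuration. In that respect this road is better: the chosen plan spends steps 12 to 14 on correcting C3. The weak points are that A5 has no C7 isopropenyl group, so the two hydroxyls must be told apart, C8 oxidised, C7 functionalised through the enolate and C8 reduced back from the right face. The face of the new diol relative to ring A also depends on a single transition-state preference. Finally, A4 is a cyclohexane with four stereocentres including the quaternary one, which is most of the real work. The chosen plan forms the quaternary centre and both rings in one step.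

**Alternative 3:** The cut is biosynthetic: aristolochene synthase ionises the diphosphate A6, closes the ten-membered ring and then the decalin, and a hydride shift and a methyl shift give (+)-aristolochene A7. A7 has the configuration of 33 at C4, C5 and C7. In step count for the carbon framework this road is clearly superior: one step from an achiral precursor to all fifteen carbons and three stereocentres. The weak points lie after the key step. A7 has no oxygen, and the target needs hydroxyls at C3 (an unactivated methylene, needing an oxidase or a directed C–H oxidation), C8 and C9 (the alkene of A7 is C9=C10, so oxygen must be moved onto C8 and H10 set trans). All of this must be done beside the isopropenyl alkene, and the enzyme must supply useful quantities. The chosen plan answers with every oxygen placed by construction and no late C–H oxidation.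

Key step: step 8

Remark on numbering: eremophilane locants are used for bicyclic compounds (C14 = methyl carbon on C5, C15 = carbon on C4, C11–C13 = isopropenyl); β is the face of C14, α the opposite face; in 15–22 and 31–33 C14 and C15 are β, the isopropenyl group and H10 are α.

Assumption: (S)-pent-1-yn-3-ol (23) is bought as the single enantiomer; lipase resolution of the racemate would supply it otherwise.

## Steps

Step 1
Reactants: 1 2-deoxy-D-ribose
Product: 2 2-deoxy-3,4-O-isopropylidene-D-erythro-pentopyranose (lactol; anomeric mixture)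
Conditions: 2-methoxypropene, PPTS (cat.), EtOAc, 0 °C to rt
Reagents that add atoms: 2-methoxypropene, COC(C)=C
Why: Kinetic acetonide formation on the cis-3,4-diol of the pyranose form; the anomeric hydroxyl stays free as a masked aldehyde and no stereocentre is touched.

Step 2
Reactants: 2 lactol acetonide; 3 N-methoxy-N-methyl-2-(triphenyl-λ5-phosphanylidene)acetamide
Product: 4 (2E)-4-[(4S,5R)-5-(hydroxymethyl)-2,2-dimethyl-1,3-dioxolan-4-yl]-N-methoxy-N-methylbut-2-enamide
Conditions: PhCO2H (cat.), THF, reflux
Reagents that add atoms: none
Why: Wittig olefination of the lactol through its open hydroxy aldehyde; the stabilised ylide gives the (E)-alkene and frees the C7 hydroxyl. The amide is a poor Michael acceptor, so oxa-Michael closure to a tetrahydropyran should be slow.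

Step 3
Reactants: 4 hydroxy enamide; 5 1-(triphenyl-λ5-phosphanylidene)propan-2-one
Product: 7 (2E)-N-methoxy-N-methyl-4-[(4S,5R)-2,2-dimethyl-5-[(1E)-3-oxobut-1-en-1-yl]-1,3-dioxolan-4-yl]but-2-enamide, via aldehyde 6 (not isolated)
Conditions: DMP, CH2Cl2, 0 °C to rt; then 5, rt
Reagents that add atoms: none
Why: Dess–Martin oxidation followed in the same flask by Wittig olefination; trapping the α-alkoxy aldehyde at once avoids epimerisation at C8, and the stabilised ylide gives the (E)-enone.

Step 4
Reactants: 7 enone amide; 8 isopropenylmagnesium bromide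
Product: 10 (2E)-N-methoxy-N-methyl-4-[(4S,5R)-2,2-dimethyl-5-[(3S)-2-methyl-5-oxohex-1-en-3-yl]-1,3-dioxolan-4-yl]but-2-enamide, via trimethylsilyl enol ether 9 (not isolated)
Conditions: 8 (2 equiv per Cu), CuI, THF, −40 °C; then Me3SiCl, 7, −78 °C; aq. NH4Cl, then aq. citric acid
Reagents that add atoms: none
Why: Me3SiCl-accelerated conjugate addition of the cuprate [CH2=C(CH3)]2CuMgBr; attack anti to the C8–O bond in the rotamer with C8–H eclipsing the alkene (Felkin-type, general for (E)-γ-alkoxy acceptors) sets C7 as S. With no free Grignard reagent left, the enone reacts far faster than the unsaturated Weinreb amide.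

Step 5
Reactants: 10 methyl ketone; 11 trimethyl phosphonoacetate
Product: 12 methyl (2E,5S)-5-[(4R,5S)-5-[(2E)-4-[methoxy(methyl)amino]-4-oxobut-2-en-1-yl]-2,2-dimethyl-1,3-dioxolan-4-yl]-3,6-dimethylhepta-2,6-dienoate
Conditions: NaH, THF, 0 to 50 °C; chromatography to remove the (Z)-isomer
Reagents that add atoms: none
Why: Horner–Wadsworth–Emmons olefination of the methyl ketone; the (E)-enoate (ester trans to the C6 chain) should predominate and the minor isomer is separable. The phosphonate anion is too weak a base to deprotonate C10 of the enamide.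

Step 6
Reactants: 12 enoate amide
Product: 13 methyl (2E,5S)-3,6-dimethyl-5-[(4R,5S)-2,2-dimethyl-5-[(2E)-4-oxobut-2-en-1-yl]-1,3-dioxolan-4-yl]hepta-2,6-dienoate
Conditions: i-Bu2AlH (1.1 equiv), THF, −78 °C; aq. potassium sodium tartrate
Reagents that add atoms: none
Why: Weinreb amide reduction: the chelated aluminium hemiaminal releases the aldehyde only on work-up. With one equivalent of hydride in THF at −78 °C the amide should be reduced ahead of the β,β-disubstituted enoate.

Step 7
Reactants: 13 enal ester
Product: 14 methyl (2E,5S)-5-[(4R,5S)-5-[(1E,3E)-4-(tert-butyldimethylsilyloxy)buta-1,3-dien-1-yl]-2,2-dimethyl-1,3-dioxolan-4-yl]-3,6-dimethylhepta-2,6-dienoate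
Conditions: TBSOTf, Et3N, CH2Cl2, −78 to 0 °C
Reagents that add atoms: tert-butyldimethylsilyl trifluoromethanesulfonate, CC(C)(C)[Si](C)(C)OS(=O)(=O)C(F)(F)F
Why: Soft γ-enolisation of the enal (O-silylation, then deprotonation at C10 by the amine) gives the 1-silyloxy-1,3-diene; the s-trans enal gives the (E)-enol ether and the branched C9 substituent should take the outside position, giving (E)-C10=C1. Excess amine and low temperature should keep the allylic C9–O bond from ionising.

Step 8
Reactants: 14 triene ester acetonide
Product: 15 methyl 3β-(tert-butyldimethylsilyloxy)-8α,9α-(isopropylidenedioxy)eremophila-1,11-dien-15-oate (trans-fused)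
Conditions: PhMe (0.01 M), BHT, Et3N (1 mol%), sealed silanised glass tube, 180 °C
Reagents that add atoms: none
Why: Concerted but asynchronous [4+2] cycloaddition of the (1E,3E)-1-silyloxydiene C10=C1–C2=C3 onto the tethered (E)-enoate C4=C5; the closest known reaction type is the thermal intramolecular Diels–Alder reaction of 1,7,9-decatrienoates to octalins. Ring A closes as the six-membered cycloadduct through the new C3–C4 and C5–C10 bonds, and ring B closes in the same event as the six-membered ring formed by the tether C6–C7–C8–C9 with C5 and C10 (tether on the diene terminus, the type 1 mode). Diene face (C10 and C5): the tether folds as a chair with O9 and the C7 isopropenyl group equatorial and the cis-dioxolane spanning one equatorial and one axial site; attack on the other face would force both groups axial and syn to the C5 methyl group. Ring fusion: in the ester-endo transition state the C5 methyl group lies cis to the C10–C9 bond and trans to H10, which is the trans fusion; the competitor is the ester-exo mode on the same diene face, which would give the cis-fused C4,C5-diastereomer. This endo/exo choice is the selectivity the step needs most and rests on the endo preference of the ester, enhanced by the polarised silyloxydiene, whereas face selectivity is secured by the three tether stereocentres. C4: suprafacial addition to the (E)-enoate keeps the ester carbon cis to the C5 methyl group. C3: the (E)-enol ether places the silyloxy group cis to the C10–C9 bond (3β), and this centre is re-set in step 14. The β,β-disubstituted enoate is a slow dienophile, hence high dilution, a radical inhibitor, acid-free glass and 180 °C.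

Step 9
Reactants: 15 octalin ester
Product: 16 3β-(tert-butyldimethylsilyloxy)-8α,9α-(isopropylidenedioxy)eremophila-1,11-dien-15-ol
Conditions: i-Bu2AlH (2.5 equiv), CH2Cl2, −78 to 0 °C; aq. potassium sodium tartrate
Reagents that add atoms: none
Why: Ester reduction to the primary alcohol; the neutral aluminium alkoxide should not trigger 1,3-silyl migration from O3, and silyl ether, acetonide and alkenes are inert.

Step 10
Reactants: 16 primary alcohol
Product: 17 3β-(tert-butyldimethylsilyloxy)-8α,9α-(isopropylidenedioxy)eremophila-1,11-dien-15-yl 4-toluenesulfonate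
Conditions: TsCl, pyridine, DMAP (cat.), 0 °C to rt
Reagents that add atoms: 4-toluenesulfonyl chloride, Cc1ccc(cc1)S(Cl)(=O)=O
Why: Sulfonylation of the only free hydroxyl, a primary one.

Step 11
Reactants: 17 tosylate
Product: 18 3β-(tert-butyldimethylsilyloxy)-8α,9α-(isopropylidenedioxy)eremophila-1,11-diene
Conditions: LiBHEt3, THF, 0 °C to reflux
Reagents that add atoms: none
Why: SN2 hydride displacement of the primary tosylate turns C15 into the methyl group. O3 is silylated, so oxetane formation or fragmentation of a 1,3-hydroxy sulfonate cannot intervene.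

Step 12
Reactants: 18 silyl ether
Product: 19 8α,9α-(isopropylidenedioxy)eremophila-1,11-dien-3β-ol
Conditions: Bu4NF, THF, rt to 50 °C
Reagents that add atoms: none
Why: Fluoride cleavage of the hindered allylic silyl ether; nothing else in the molecule responds to fluoride.

Step 13
Reactants: 19 allylic alcohol
Product: 20 8α,9α-(isopropylidenedioxy)eremophila-1,11-dien-3-one
Conditions: DMP, CH2Cl2, 0 °C to rt
Reagents that add atoms: none
Why: Dess–Martin oxidation of the allylic alcohol to the enone. C4 becomes enolisable, but its methyl group is already equatorial and cis to C14, the arrangement expected to be the stable one.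

Step 14
Reactants: 20 ring A enone
Product: 22 8α,9α-(isopropylidenedioxy)eremophil-11-en-3α-ol, via saturated ketone 21 (not isolated)
Conditions: Li (excess), NH3(l)/THF, EtOH, −78 to −33 °C; NH4Cl
Reagents that add atoms: none
Why: Dissolving-metal (Birch-type) reduction: the enone is reduced to the saturated ketone, which with ethanol present is reduced further under thermodynamic control to the equatorial 3α-alcohol (3R), trans to the C4 methyl group. Hydride reagents would be pushed to the equatorial path by the syn-axial C14 and give the axial epimer; the isopropenyl group and the acetonide are inert to these conditions.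

Step 15
Reactants: 23 (S)-pent-1-yn-3-ol
Product: 24 (S)-tert-butyldimethyl(pent-1-yn-3-yloxy)silane
Conditions: TBSCl, imidazole, DMF, rt
Reagents that add atoms: tert-butyldimethylsilyl chloride, CC(C)(C)[Si](C)(C)Cl
Why: Standard silylation of a secondary alcohol; it masks the hydroxyl for the acetylide chemistry of the next step.

Step 16
Reactants: 24 silyl ether of the alkynol
Product: 26 tert-butyl (S)-4-(tert-butyldimethylsilyloxy)hex-2-ynoate, via lithium acetylide 25 (not isolated)
Conditions: n-BuLi, THF, −78 °C; then Boc2O, −78 to 0 °C
Reagents that add atoms: di-tert-butyl dicarbonate, CC(C)(C)OC(=O)OC(=O)OC(C)(C)C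
Why: Deprotonation of the terminal alkyne and C-acylation of the acetylide by the dicarbonate gives the tert-butyl ynoate directly; the stereocentre is not involved.

Step 17
Reactants: 26 silyl ether ynoate
Product: 27 tert-butyl (S)-4-hydroxyhex-2-ynoate
Conditions: HF·pyridine, THF, 0 °C to rt
Reagents that add atoms: none
Why: Acidic fluoride removes the silyl group without exposing the ynoate to basic fluoride or alkoxide; the tert-butyl ester survives.

Step 18
Reactants: 27 hydroxy ynoate; 28 hex-2-ynoic acid
Product: 29 tert-butyl (S)-4-(hex-2-ynoyloxy)hex-2-ynoate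
Conditions: DCC, DMAP (cat.), CH2Cl2, 0 °C
Reagents that add atoms: none
Why: Steglich esterification; an ynoic acid has no alkene geometry to lose on activation, and low temperature with catalytic DMAP limits conjugate addition.

Step 19
Reactants: 29 tert-butyl diester
Product: 30 (S)-4-(hex-2-ynoyloxy)hex-2-ynoic acid
Conditions: CF3CO2H, CH2Cl2, 0 °C to rt
Reagents that add atoms: none
Why: Acidolysis of the tert-butyl ester (loss of 2-methylpropene) frees the carboxyl group without base or nucleophile, so the inner propargylic ester is untouched.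

Step 20
Reactants: 22 core alcohol; 30 side-chain acid
Product: 31 8α,9α-(isopropylidenedioxy)eremophil-11-en-3α-yl (S)-4-(hex-2-ynoyloxy)hex-2-ynoate
Conditions: DCC, DMAP (cat.), CH2Cl2, 0 °C to rt
Reagents that add atoms: none
Why: Steglich esterification of the only free hydroxyl, an equatorial secondary alcohol, with retention at C3; the diol is masked, so acylation can only occur at O3.

Step 21
Reactants: 31 ester acetonide
Product: 32 8α,9α-dihydroxyeremophil-11-en-3α-yl (S)-4-(hex-2-ynoyloxy)hex-2-ynoate
Conditions: AcOH/H2O (4:1), 50 °C
Reagents that add atoms: none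
Why: Acid-catalysed acetonide hydrolysis under conditions too mild to protonate the isopropenyl group; at the ynoate stage the side chain can neither isomerise nor lactonise.

Step 22
Reactants: 32 diol bis-ynoate
Product: 33 (3R,4R,5R,7S,8R,9S,10R)-8,9-dihydroxyeremophil-11-en-3-yl (2Z,4S)-4-[(2Z)-hex-2-enoyloxy]hex-2-enoate (CNP0271544.1)
Conditions: H2 (1 atm), Pd/CaCO3 poisoned with Pb(OAc)2, quinoline, EtOAc, rt; stopped after 2 equiv H2
Reagents that add atoms: none
Why: Syn semihydrogenation of both conjugated alkynes on the poisoned palladium surface gives the two (Z)-enoates. Alkynes bind far more strongly than the hindered 1,1-disubstituted alkene, which should be left alone.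

## Compound list

1 | 2-deoxy-D-ribose | O=CC[C@H](O)[C@H](O)CO | starting material
2 | 2-deoxy-3,4-O-isopropylidene-D-erythro-pentopyranose | OC1C[C@@H]2OC(C)(C)O[C@@H]2CO1 | intermediate
3 | N-methoxy-N-methyl-2-(triphenyl-λ5-phosphanylidene)acetamide | CON(C)C(=O)C=P(c1ccccc1)(c1ccccc1)c1ccccc1 | starting material
4 | (2E)-4-[(4S,5R)-5-(hydroxymethyl)-2,2-dimethyl-1,3-dioxolan-4-yl]-N-methoxy-N-methylbut-2-enamide | CON(C)C(=O)/C=C/C[C@@H]1OC(C)(C)O[C@@H]1CO | intermediate
5 | 1-(triphenyl-λ5-phosphanylidene)propan-2-one | CC(=O)C=P(c1ccccc1)(c1ccccc1)c1ccccc1 | starting material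
6 | (2E)-4-[(4S,5S)-5-formyl-2,2-dimethyl-1,3-dioxolan-4-yl]-N-methoxy-N-methylbut-2-enamide (not isolated) | CON(C)C(=O)/C=C/C[C@@H]1OC(C)(C)O[C@@H]1C=O | intermediate
7 | (2E)-N-methoxy-N-methyl-4-[(4S,5R)-2,2-dimethyl-5-[(1E)-3-oxobut-1-en-1-yl]-1,3-dioxolan-4-yl]but-2-enamide | CON(C)C(=O)/C=C/C[C@@H]1OC(C)(C)O[C@@H]1/C=C/C(C)=O | intermediate
8 | isopropenylmagnesium bromide | C=C(C)[Mg]Br | starting material
9 | (2E)-N-methoxy-N-methyl-4-[(4S,5R)-2,2-dimethyl-5-[(3S)-2-methyl-5-(trimethylsilyloxy)hexa-1,4-dien-3-yl]-1,3-dioxolan-4-yl]but-2-enamide (enol ether geometry not defined; not isolated) | CON(C)C(=O)/C=C/C[C@@H]1OC(C)(C)O[C@@H]1[C@@H](C=C(C)O[Si](C)(C)C)C(C)=C | intermediate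
10 | (2E)-N-methoxy-N-methyl-4-[(4S,5R)-2,2-dimethyl-5-[(3S)-2-methyl-5-oxohex-1-en-3-yl]-1,3-dioxolan-4-yl]but-2-enamide | CON(C)C(=O)/C=C/C[C@@H]1OC(C)(C)O[C@@H]1[C@@H](CC(C)=O)C(C)=C | intermediate
11 | trimethyl phosphonoacetate | COC(=O)CP(=O)(OC)OC | starting material
12 | methyl (2E,5S)-5-[(4R,5S)-5-[(2E)-4-[methoxy(methyl)amino]-4-oxobut-2-en-1-yl]-2,2-dimethyl-1,3-dioxolan-4-yl]-3,6-dimethylhepta-2,6-dienoate | CON(C)C(=O)/C=C/C[C@@H]1OC(C)(C)O[C@@H]1[C@@H](C/C(C)=C/C(=O)OC)C(C)=C | intermediate
13 | methyl (2E,5S)-3,6-dimethyl-5-[(4R,5S)-2,2-dimethyl-5-[(2E)-4-oxobut-2-en-1-yl]-1,3-dioxolan-4-yl]hepta-2,6-dienoate | O=C/C=C/C[C@@H]1OC(C)(C)O[C@@H]1[C@@H](C/C(C)=C/C(=O)OC)C(C)=C | intermediate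
14 | methyl (2E,5S)-5-[(4R,5S)-5-[(1E,3E)-4-(tert-butyldimethylsilyloxy)buta-1,3-dien-1-yl]-2,2-dimethyl-1,3-dioxolan-4-yl]-3,6-dimethylhepta-2,6-dienoate | C=C(C)[C@H](C/C(C)=C/C(=O)OC)[C@H]1OC(C)(C)O[C@H]1/C=C/C=C/O[Si](C)(C)C(C)(C)C | intermediate
15 | methyl 3β-(tert-butyldimethylsilyloxy)-8α,9α-(isopropylidenedioxy)eremophila-1,11-dien-15-oate | C=C(C)[C@@H]1C[C@]2(C)[C@@H](C(=O)OC)[C@@H](O[Si](C)(C)C(C)(C)C)C=C[C@H]2[C@@H]3OC(C)(C)O[C@H]13 | intermediate
16 | 3β-(tert-butyldimethylsilyloxy)-8α,9α-(isopropylidenedioxy)eremophila-1,11-dien-15-ol | C=C(C)[C@@H]1C[C@]2(C)[C@@H](CO)[C@@H](O[Si](C)(C)C(C)(C)C)C=C[C@H]2[C@@H]3OC(C)(C)O[C@H]13 | intermediate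
17 | 3β-(tert-butyldimethylsilyloxy)-8α,9α-(isopropylidenedioxy)eremophila-1,11-dien-15-yl 4-toluenesulfonate | C=C(C)[C@@H]1C[C@]2(C)[C@@H](COS(=O)(=O)c4ccc(C)cc4)[C@@H](O[Si](C)(C)C(C)(C)C)C=C[C@H]2[C@@H]3OC(C)(C)O[C@H]13 | intermediate
18 | 3β-(tert-butyldimethylsilyloxy)-8α,9α-(isopropylidenedioxy)eremophila-1,11-diene | C=C(C)[C@@H]1C[C@]2(C)[C@@H](C)[C@@H](O[Si](C)(C)C(C)(C)C)C=C[C@H]2[C@@H]3OC(C)(C)O[C@H]13 | intermediate
19 | 8α,9α-(isopropylidenedioxy)eremophila-1,11-dien-3β-ol | C=C(C)[C@@H]1C[C@]2(C)[C@@H](C)[C@@H](O)C=C[C@H]2[C@@H]3OC(C)(C)O[C@H]13 | intermediate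
20 | 8α,9α-(isopropylidenedioxy)eremophila-1,11-dien-3-one | C=C(C)[C@@H]1C[C@]2(C)[C@@H](C)C(=O)C=C[C@H]2[C@@H]3OC(C)(C)O[C@H]13 | intermediate
21 | 8α,9α-(isopropylidenedioxy)eremophil-11-en-3-one (not isolated) | C=C(C)[C@@H]1C[C@]2(C)[C@@H](C)C(=O)CC[C@H]2[C@@H]3OC(C)(C)O[C@H]13 | intermediate
22 | 8α,9α-(isopropylidenedioxy)eremophil-11-en-3α-ol | C=C(C)[C@@H]1C[C@]2(C)[C@@H](C)[C@H](O)CC[C@H]2[C@@H]3OC(C)(C)O[C@H]13 | intermediate
23 | (S)-pent-1-yn-3-ol | CC[C@H](O)C#C | starting material
24 | (S)-tert-butyldimethyl(pent-1-yn-3-yloxy)silane | CC[C@H](O[Si](C)(C)C(C)(C)C)C#C | intermediate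
25 | lithium acetylide of 24 (not isolated) | CC[C@H](O[Si](C)(C)C(C)(C)C)C#C[Li] | intermediate
26 | tert-butyl (S)-4-(tert-butyldimethylsilyloxy)hex-2-ynoate | CC[C@H](O[Si](C)(C)C(C)(C)C)C#CC(=O)OC(C)(C)C | intermediate
27 | tert-butyl (S)-4-hydroxyhex-2-ynoate | CC[C@H](O)C#CC(=O)OC(C)(C)C | intermediate
28 | hex-2-ynoic acid | CCCC#CC(=O)O | starting material
29 | tert-butyl (S)-4-(hex-2-ynoyloxy)hex-2-ynoate | CC[C@H](OC(=O)C#CCCC)C#CC(=O)OC(C)(C)C | intermediate
30 | (S)-4-(hex-2-ynoyloxy)hex-2-ynoic acid | CC[C@H](OC(=O)C#CCCC)C#CC(=O)O | intermediate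
31 | 8α,9α-(isopropylidenedioxy)eremophil-11-en-3α-yl (S)-4-(hex-2-ynoyloxy)hex-2-ynoate | C=C(C)[C@@H]1C[C@]2(C)[C@@H](C)[C@H](OC(=O)C#C[C@H](CC)OC(=O)C#CCCC)CC[C@H]2[C@@H]3OC(C)(C)O[C@H]13 | intermediate
32 | 8α,9α-dihydroxyeremophil-11-en-3α-yl (S)-4-(hex-2-ynoyloxy)hex-2-ynoate | C=C(C)[C@@H]1C[C@]2(C)[C@@H](C)[C@H](OC(=O)C#C[C@H](CC)OC(=O)C#CCCC)CC[C@H]2[C@H](O)[C@@H]1O | intermediate
33 | (3R,4R,5R,7S,8R,9S,10R)-8,9-dihydroxyeremophil-11-en-3-yl (2Z,4S)-4-[(2Z)-hex-2-enoyloxy]hex-2-enoate | C=C(C)[C@@H]1C[C@]2(C)[C@@H](C)[C@H](OC(=O)/C=C\[C@H](CC)OC(=O)/C=C\CCC)CC[C@H]2[C@H](O)[C@@H]1O | target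

## Step count and least certain steps

Total step count: 22. Longest linear sequence: 17 steps (steps 1–14 and 20–22); the side-chain acid 30 takes 5 steps (15–19).

**Step 8 (key step).** Two things are most likely to go wrong: too little preference for the ester-endo mode, so that the cis-fused C4,C5-diastereomer forms beside 15, and slow cycloaddition of the trisubstituted enoate, so that the silyl dienol ether degrades first. The fallback raises the dienophile to the aldehyde level, which should react at lower temperature with a stronger endo preference. It sets out from 14: reduction of the ester with i-Bu2AlH gives the allylic alcohol F1, oxidation with MnO2 gives the trienal F2, and heating in toluene near 100 °C gives the octalin aldehyde F3. Reduction with NaBH4 returns to the route at 16.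

**Step 7.** The γ-deprotonation may give poor control of the C10=C1 geometry (only the E isomer can cyclise), and the silyl triflate may ionise the allylic C9–O bond of the product, with loss of the acetonide oxygen. The fallback replaces the silyl dienol ether by a dienyl ester, which needs no Lewis acidic silylating agent, survives chromatography and can be equilibrated to the (E,E) isomer with a trace of iodine. It sets out from 13: Ac2O, Et3N and DMAP give the dienyl acetate F4, thermal cycloaddition gives the acetoxy octalin ester F5, and LiAlH4 cleaves acetate and ester to the diol F6. Tosylation of the primary hydroxyl gives the hydroxy tosylate F7, and silylation with TBSOTf and 2,6-lutidine returns to the route at 17.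

**Step 6.** The aluminium hydride may reduce the enoate as well, or over-reduce the amide. The fallback changes the spectator ester to one that is inert to the hydride at −78 °C. It sets out from 10: olefination with tert-butyl diethylphosphonoacetate gives the tert-butyl enoate amide F8, i-Bu2AlH gives the tert-butyl ester enal F9, silyl enolisation gives the tert-butyl ester triene F10, and cycloaddition gives the tert-butyl octalin ester F11. Reduction with LiAlH4 returns to the route at 16.

**Step 4.** Facial selectivity of the cuprate addition may erode if the reactive rotamer is not well defined by the cis-dioxolane, and stray organomagnesium reagent may attack the amide. The fallback replaces substrate control by catalyst control. It sets out from 7: rhodium-catalysed conjugate addition of potassium isopropenyltrifluoroborate with [Rh(cod)Cl]2 and the BINAP enantiomer that reinforces anti addition, in aqueous dioxane, leads directly to 10; no new compound is made.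

**Step 14.** The second reduction may stop part-way, leaving mixtures of ketone and alcohol, or thermodynamic control at C3 may be incomplete. The fallback sets C3 by substitution instead. It sets out from 20: conjugate reduction with [(Ph3P)CuH]6 gives 21, now isolated; LiBH(s-Bu)3 attacks from the equatorial side to give the axial 3β-alcohol F12; Mitsunobu inversion with 4-nitrobenzoic acid, PPh3 and DIAD gives the 3α-(4-nitrobenzoate) F13; methanolysis with K2CO3 returns to the route at 22.

**Step 22.** Hydrogenation may run on to the saturated esters or touch the isopropenyl group, or may stop at a mono-alkyne. The fallback forms the (Z)-alkenes on the small fragment, where over-reduction costs little and there is no competing alkene. It sets out from 29: the same semihydrogenation gives the (Z,Z)-tert-butyl ester F14, CF3CO2H gives the (Z,Z)-acid F15, and Yamaguchi esterification with 22 (2,4,6-trichlorobenzoyl chloride, Et3N, then DMAP) gives the acetonide of the target F16. Aqueous acetic acid returns to the route at 33. The price is the risk of Z-to-E isomerisation during carboxyl activation, which the main route avoids.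

## Further compounds

F1 | step 8 | (2E,5S)-5-[(4R,5S)-5-[(1E,3E)-4-(tert-butyldimethylsilyloxy)buta-1,3-dien-1-yl]-2,2-dimethyl-1,3-dioxolan-4-yl]-3,6-dimethylhepta-2,6-dien-1-ol | C=C(C)[C@H](C/C(C)=C/CO)[C@H]1OC(C)(C)O[C@H]1/C=C/C=C/O[Si](C)(C)C(C)(C)C
F2 | step 8 | (2E,5S)-5-[(4R,5S)-5-[(1E,3E)-4-(tert-butyldimethylsilyloxy)buta-1,3-dien-1-yl]-2,2-dimethyl-1,3-dioxolan-4-yl]-3,6-dimethylhepta-2,6-dienal | C=C(C)[C@H](C/C(C)=C/C=O)[C@H]1OC(C)(C)O[C@H]1/C=C/C=C/O[Si](C)(C)C(C)(C)C
F3 | step 8 | 3β-(tert-butyldimethylsilyloxy)-8α,9α-(isopropylidenedioxy)eremophila-1,11-dien-15-al | C=C(C)[C@@H]1C[C@]2(C)[C@@H](C=O)[C@@H](O[Si](C)(C)C(C)(C)C)C=C[C@H]2[C@@H]3OC(C)(C)O[C@H]13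
F4 | step 7 | methyl (2E,5S)-5-[(4R,5S)-5-[(1E,3E)-4-acetoxybuta-1,3-dien-1-yl]-2,2-dimethyl-1,3-dioxolan-4-yl]-3,6-dimethylhepta-2,6-dienoate | C=C(C)[C@H](C/C(C)=C/C(=O)OC)[C@H]1OC(C)(C)O[C@H]1/C=C/C=C/OC(C)=O
F5 | step 7 | methyl 3β-acetoxy-8α,9α-(isopropylidenedioxy)eremophila-1,11-dien-15-oate | C=C(C)[C@@H]1C[C@]2(C)[C@@H](C(=O)OC)[C@@H](OC(C)=O)C=C[C@H]2[C@@H]3OC(C)(C)O[C@H]13
F6 | step 7 | 8α,9α-(isopropylidenedioxy)eremophila-1,11-diene-3β,15-diol | C=C(C)[C@@H]1C[C@]2(C)[C@@H](CO)[C@@H](O)C=C[C@H]2[C@@H]3OC(C)(C)O[C@H]13
F7 | step 7 | 3β-hydroxy-8α,9α-(isopropylidenedioxy)eremophila-1,11-dien-15-yl 4-toluenesulfonate | C=C(C)[C@@H]1C[C@]2(C)[C@@H](COS(=O)(=O)c4ccc(C)cc4)[C@@H](O)C=C[C@H]2[C@@H]3OC(C)(C)O[C@H]13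
F8 | step 6 | tert-butyl (2E,5S)-5-[(4R,5S)-5-[(2E)-4-[methoxy(methyl)amino]-4-oxobut-2-en-1-yl]-2,2-dimethyl-1,3-dioxolan-4-yl]-3,6-dimethylhepta-2,6-dienoate | CON(C)C(=O)/C=C/C[C@@H]1OC(C)(C)O[C@@H]1[C@@H](C/C(C)=C/C(=O)OC(C)(C)C)C(C)=C
F9 | step 6 | tert-butyl (2E,5S)-3,6-dimethyl-5-[(4R,5S)-2,2-dimethyl-5-[(2E)-4-oxobut-2-en-1-yl]-1,3-dioxolan-4-yl]hepta-2,6-dienoate | O=C/C=C/C[C@@H]1OC(C)(C)O[C@@H]1[C@@H](C/C(C)=C/C(=O)OC(C)(C)C)C(C)=C
F10 | step 6 | tert-butyl (2E,5S)-5-[(4R,5S)-5-[(1E,3E)-4-(tert-butyldimethylsilyloxy)buta-1,3-dien-1-yl]-2,2-dimethyl-1,3-dioxolan-4-yl]-3,6-dimethylhepta-2,6-dienoate | C=C(C)[C@H](C/C(C)=C/C(=O)OC(C)(C)C)[C@H]1OC(C)(C)O[C@H]1/C=C/C=C/O[Si](C)(C)C(C)(C)C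
F11 | step 6 | tert-butyl 3β-(tert-butyldimethylsilyloxy)-8α,9α-(isopropylidenedioxy)eremophila-1,11-dien-15-oate | C=C(C)[C@@H]1C[C@]2(C)[C@@H](C(=O)OC(C)(C)C)[C@@H](O[Si](C)(C)C(C)(C)C)C=C[C@H]2[C@@H]3OC(C)(C)O[C@H]13
F12 | step 14 | 8α,9α-(isopropylidenedioxy)eremophil-11-en-3β-ol | C=C(C)[C@@H]1C[C@]2(C)[C@@H](C)[C@@H](O)CC[C@H]2[C@@H]3OC(C)(C)O[C@H]13
F13 | step 14 | 8α,9α-(isopropylidenedioxy)eremophil-11-en-3α-yl 4-nitrobenzoate | C=C(C)[C@@H]1C[C@]2(C)[C@@H](C)[C@H](OC(=O)c4ccc(cc4)[N+](=O)[O-])CC[C@H]2[C@@H]3OC(C)(C)O[C@H]13
F14 | step 22 | tert-butyl (2Z,4S)-4-[(2Z)-hex-2-enoyloxy]hex-2-enoate | CC(C)(C)OC(=O)/C=C\[C@H](CC)OC(=O)/C=C\CCC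
F15 | step 22 | (2Z,4S)-4-[(2Z)-hex-2-enoyloxy]hex-2-enoic acid | OC(=O)/C=C\[C@H](CC)OC(=O)/C=C\CCC
F16 | step 22 | 8α,9α-(isopropylidenedioxy)eremophil-11-en-3α-yl (2Z,4S)-4-[(2Z)-hex-2-enoyloxy]hex-2-enoate | C=C(C)[C@@H]1C[C@]2(C)[C@@H](C)[C@H](OC(=O)/C=C\[C@H](CC)OC(=O)/C=C\CCC)CC[C@H]2[C@@H]3OC(C)(C)O[C@H]13
F0 | step 4 | none | none
A1 | alternative 1 | 6-methoxy-5-methyl-3,4-dihydronaphthalen-1(2H)-one | COc1ccc2c(c1C)CCCC2=O
A2 | alternative 1 | 5(10)-ene allylic alcohol with C3 ethylene ketal, C4 methyl and C9 hydroxyl | C1CC2=C(CCC3(OCCO3)[C@@H]2C)[C@@H](O)C1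
A3 | alternative 1 | 5,10-methano adduct (cyclopropane on the hydroxyl face) | C1C[C@]23C[C@@]3(CCC4(OCCO4)[C@@H]2C)[C@@H](O)C1
A4 | alternative 2 | 1,6-dialdehyde (ring A with C5 3-oxopropyl and C10 formyl groups, 3-O-(4-methoxybenzyl)) | O=CCC[C@]1(C)[C@@H](C)[C@H](OCc2ccc(OC)cc2)CC[C@H]1C=O
A5 | alternative 2 | 7-unsubstituted core 8α,9α-diol, 3-O-(4-methoxybenzyl) ether | C1C[C@]2(C)[C@@H](C)[C@H](OCc3ccc(OC)cc3)CC[C@H]2[C@H](O)[C@@H]1O
A6 | alternative 3 | (2E,6E)-farnesyl diphosphate | CC(C)=CCC/C(C)=C/CC/C(C)=C/COP(=O)(O)OP(=O)(O)O
A7 | alternative 3 | (+)-aristolochene | C=C(C)[C@@H]1C[C@]2(C)[C@@H](C)CCCC2=CC1
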